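In north starting material has a half-life of 0.89 h by the forward rate of its step, shorter than the 0.21 d of catalyst intermediate, each with the other concentrations as charged.

    starting material + free catalyst ⇌ free catalyst + open intermediate (K1 = 2.93, k1 = 0.0902 /M/s)
    free catalyst + open intermediate ⇌ catalyst intermediate (K2 = 153 /M, k2 = 0.0407 /M/s)
    partner + catalyst intermediate → free catalyst + target (k3 = 0.00196 /M/s)
    crystals ⇌ target, rate k4*(cs4 - [target]) while solid is left; crystals form when [target] > cs4 (cs4 = 7.6 mM, k4 = 0.00155 /s)

| flask | starting material | partner | free catalyst | time |
|---|---|---|---|---|
| north | 16 mM | 19.2 mM | 2.4 mM | 2.5 d |
| south-west | 16 mM | 19.2 mM | 2.4 mM | 5.0 d |
| north-east | 16 mM | 19.2 mM | 2.4 mM | 10 d |

- which of these there is most of at the end, counted by the starting material in it, north (open intermediate / target / starting material)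
- which of these there is most of at the end, counted by the starting material in it, south-west (open intermediate / target / starting material)
- which of these there is most of at the end, counted by the starting material in it, north-east (open intermediate / target / starting material)
- final amount of the leader among these, as a percentage of the starting material charged, in north
- final amount of the leader among these, as a percentage of the starting material charged, in south-west
- final amount of the leader among these, as a percentage of the starting material charged, in north-east

- target is meant together with its crystals
- solid, in amounts per volume of the solution: crystals
- run time (north): 2.5 d

The partner step has no way back and partner is charged above starting material, so starting material is the limiting reagent and the end state is target. The open question is how far each flask gets along the way.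

The time scales of north form a ladder. On the first rung, starting material and open intermediate share their pool by 2.93, which leaves 74.6% of it open. On the next rung, open intermediate binds catalyst on 0.082 d, so the catalyst divides between its free and bound forms while the pool stays balanced. On the last rung, catalyst intermediate meets partner on 0.21 d, so my reckoning takes the partner step as the rate-limiting step.

The ceiling of the flask is the pace with the whole catalyst charge as catalyst intermediate and [partner] at its charge, 7.80 mM/d. Ceiling times run time over the starting material charged comes to 1.22 in north; this ceiling count tells how many charges the ceiling could turn over in the time.

My own reckoning for north takes the pace at half time and supposes a quarter of the charge gone by then. Leaving aside what catalyst intermediate holds, the pool is then 12.0 mM, with 8.95 mM open, and [partner] is 15.2 mM. Binding at equilibrium holds 57.8% of the catalyst, so the pace is 3.57 mM/d. Over the run that gives 55.8% target against 33.0% open intermediate, so target leads north. The reckoning stops there.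

The forecast names target as leader in north, south-west and north-east, with 49%, 71% and 88%, holding that “the slow partner step sets the pace”. Its figure for north stands below mine.

The simulation gives target as leader in north, south-west and north-east, with 47.8%, 70.2% and 87.9%, so the forecast holds within its margins and my reckoning runs high.

North thus earned 39.2% of its ceiling count. Part of the shortfall is catalyst intermediate falling back, acting together with the time allowed: without the falling back north reaches 70.0%, and a run ten times as long reaches 98.4%. In the neighbour of north charged with 12 mM of partner, the count is 0.762, and at the same earned share it gives 29.9% target. That flask holds 31.8% target, less than its 44.9% open intermediate.

Its constants are invented; the rest is arithmetic.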